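**Retrosynthetic overview**

- The strategy rests on C3 of indole A (the 6-methoxyindole). It carries ring C and the benzo ring of indole A, so before closure it is a doubly benzylic, acidic CH2 ortho to the nitrogen, which holds C2 as an isocyanide carbon.
- Last skeletal disconnection: C2–C3 of indole A, made by adding the diarylmethane carbanion to the ortho isocyanide. The isocyanide traces back through formamide and aniline to an ortho-nitro diarylmethane.
- The CH2–ring C bond comes from a Negishi benzylation of a ring C zinc reagent with 4-methoxy-2-nitrobenzyl bromide. The ring C–indole B bond comes from a Negishi coupling of an indol-3-ylzinc with 1,4-dibromo-2,3,5,6-tetramethoxybenzene.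
- Ring order: ring C and indole B are bought; the pyrrole ring of indole A is the only ring formed (step 9). N-desilylation and O-debenzylation follow.

Key step: step 9

Remark on the chemistry: the target has no stereocentre, and both ortho positions of ring C at each biaryl axis carry methoxy groups, so there is no axial chirality and no stereocontrol is needed.

**Route**

Step 1
Reactants: 1 1,2,4,5-tetramethoxybenzene
Product: 2 1,4-dibromo-2,3,5,6-tetramethoxybenzene
Conditions: Br2 (2.1 equiv), CH2Cl2, 0 °C → rt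
Reagents that add atoms: bromine, BrBr
Why: Electrophilic aromatic bromination at the only two free positions, each activated by two ortho methoxy groups, should give the para-dibromide.

Step 2
Reactants: 3 5-(benzyloxy)indole
Product: 5 5-(benzyloxy)-3-bromo-1-(triisopropylsilyl)indole, via N-silylindole 4 (not isolated)
Conditions: n-BuLi, THF, −78 → 0 °C; TIPSCl, 0 °C; then NBS, −78 °C, dark
Reagents that add atoms: chlorotriisopropylsilane, CC(C)[Si](Cl)(C(C)C)C(C)C; N-bromosuccinimide, O=C1CCC(=O)N1Br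
Why: N-lithiation and silylation followed by electrophilic bromination in the same flask should place bromine at C3, the most nucleophilic position of the N-silylindole, the bulky silyl group shielding C2.

Step 3
Reactants: 5 5-(benzyloxy)-3-bromo-1-(triisopropylsilyl)indole; 2 1,4-dibromo-2,3,5,6-tetramethoxybenzene
Product: 8 5-(benzyloxy)-3-(4-bromo-2,3,5,6-tetramethoxyphenyl)-1-(triisopropylsilyl)indole, via 3-lithioindole 6 (not isolated), via indol-3-ylzinc chloride 7 (not isolated)
Conditions: t-BuLi (2 equiv), THF, −78 °C; ZnCl2, −78 °C → rt; then 2 (3 equiv), Pd2(dba)3 (2.5 mol %), SPhos (10 mol %), THF, 60 °C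
Reagents that add atoms: none
Why: Negishi coupling, in which bromine–lithium exchange gives a 3-lithioindole held at C3 by the N-silyl group, transmetalation to zinc and zerovalent-palladium catalysis with a hindered biarylphosphine should join C3 to ring C, the excess of dibromide favouring single coupling.

Step 4
Reactants: 9 4-methoxy-2-nitrotoluene
Product: 10 4-methoxy-2-nitrobenzyl bromide
Conditions: NBS (1.05 equiv), AIBN (cat.), PhCF3, 85 °C
Reagents that add atoms: N-bromosuccinimide, O=C1CCC(=O)N1Br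
Why: Wohl–Ziegler radical bromination should take the benzylic methyl group, the nitro group deactivating the ring toward electrophilic bromination.

Step 5
Reactants: 8 5-(benzyloxy)-3-(4-bromo-2,3,5,6-tetramethoxyphenyl)-1-(triisopropylsilyl)indole; 10 4-methoxy-2-nitrobenzyl bromide
Product: 13 5-(benzyloxy)-3-[2,3,5,6-tetramethoxy-4-(4-methoxy-2-nitrobenzyl)phenyl]-1-(triisopropylsilyl)indole, via aryllithium 11 (not isolated), via arylzinc chloride 12 (not isolated)
Conditions: t-BuLi (2 equiv), THF, −78 °C; ZnCl2, −78 → 0 °C; then 10 (1.2 equiv), Pd(PPh3)4 (5 mol %), THF, rt → 45 °C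
Reagents that add atoms: none
Why: Negishi coupling of an arylzinc chloride with a benzylic bromide, in which fast oxidative addition of the benzyl bromide to zerovalent palladium and the tolerance of organozinc reagents for a nitro group should give the diarylmethane.

Step 6
Reactants: 13 5-(benzyloxy)-3-[2,3,5,6-tetramethoxy-4-(4-methoxy-2-nitrobenzyl)phenyl]-1-(triisopropylsilyl)indole
Product: 14 2-({4-[5-(benzyloxy)-1-(triisopropylsilyl)indol-3-yl]-2,3,5,6-tetramethoxyphenyl}methyl)-5-methoxyaniline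
Conditions: Fe powder, NH4Cl, EtOH/THF/H2O, 70 °C
Reagents that add atoms: none
Why: Dissolving-metal reduction of an aromatic nitro group under near-neutral conditions should give the aniline without touching the benzyl ether or the N-silyl group.

Step 7
Reactants: 14 2-({4-[5-(benzyloxy)-1-(triisopropylsilyl)indol-3-yl]-2,3,5,6-tetramethoxyphenyl}methyl)-5-methoxyaniline
Product: 15 N-[2-({4-[5-(benzyloxy)-1-(triisopropylsilyl)indol-3-yl]-2,3,5,6-tetramethoxyphenyl}methyl)-5-methoxyphenyl]formamide
Conditions: HCO2H, Ac2O, 55 °C (forms acetic formic anhydride); then 14, THF, 0 °C → rt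
Reagents that add atoms: acetic formic anhydride, CC(=O)OC=O, made from formic acid, OC=O, and acetic anhydride, CC(=O)OC(C)=O
Why: N-formylation of an aniline with the mixed anhydride, which transfers the less hindered and more electrophilic formyl group, should give the formamide.

Step 8
Reactants: 15 N-[2-({4-[5-(benzyloxy)-1-(triisopropylsilyl)indol-3-yl]-2,3,5,6-tetramethoxyphenyl}methyl)-5-methoxyphenyl]formamide
Product: 16 5-(benzyloxy)-3-[4-(2-isocyano-4-methoxybenzyl)-2,3,5,6-tetramethoxyphenyl]-1-(triisopropylsilyl)indole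
Conditions: POCl3, Et3N, CH2Cl2, −20 → 0 °C
Reagents that add atoms: none
Why: Dehydration of an N-aryl formamide to the isocyanide (Ugi method) should proceed by O-phosphorylation and base-induced elimination, the cold, basic medium suppressing Vilsmeier-type attack on indole B.

Step 9
Reactants: 16 5-(benzyloxy)-3-[4-(2-isocyano-4-methoxybenzyl)-2,3,5,6-tetramethoxyphenyl]-1-(triisopropylsilyl)indole
Product: 19 5-(benzyloxy)-3-[2,3,5,6-tetramethoxy-4-(6-methoxy-1H-indol-3-yl)phenyl]-1-(triisopropylsilyl)indole, via benzylic carbanion lithium salt 17 (not isolated), via N-lithioindole 18 (not isolated)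
Conditions: LDA (2.2 equiv), THF (or diglyme), −78 °C → rt; then aq NH4Cl
Reagents that add atoms: none
Why: LDA should remove one proton of the diarylmethane CH2, which is acidified by both aryl rings and by the ortho isocyano group, to give carbanion 17; this adds to the terminal isocyanide carbon to form the C2–C3 bond, and the 2-lithio-3H-indole so formed shifts its C3 proton to give N-lithioindole 18, protonated to 19 on quench. The closest known reaction type is the base-induced cyclization of ortho-alkylphenyl isocyanides to indoles (Ito–Saegusa indole synthesis), in which alpha-substituted benzylic anions give 3-substituted indoles. The pyrrole ring of indole A closes by anionic attack on the divalent isocyanide carbon in a five-membered, formally 5-endo-dig mode. No stereocentre is formed. The step needs site-selective deprotonation at the diarylmethane carbon over the benzyl ether CH2, C2–H of indole B and the methoxy groups, which the much higher acidity of the doubly benzylic position and the shielding of C2 by the triisopropylsilyl group should secure. Addition of the amide to the isocyanide carbon is limited by the low temperature, and lithium tetramethylpiperidide can replace LDA if it competes.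

Step 10
Reactants: 19 5-(benzyloxy)-3-[2,3,5,6-tetramethoxy-4-(6-methoxy-1H-indol-3-yl)phenyl]-1-(triisopropylsilyl)indole
Product: 20 5-(benzyloxy)-3-[2,3,5,6-tetramethoxy-4-(6-methoxy-1H-indol-3-yl)phenyl]-1H-indole
Conditions: TBAF, THF, 0 °C → rt
Reagents that add atoms: none
Why: Fluoride-induced N-desilylation should proceed by attack at silicon with loss of the indolyl anion, leaving the benzyl and methyl ethers untouched.

Step 11
Reactants: 20 5-(benzyloxy)-3-[2,3,5,6-tetramethoxy-4-(6-methoxy-1H-indol-3-yl)phenyl]-1H-indole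
Product: 21 3-[2,3,5,6-tetramethoxy-4-(6-methoxy-1H-indol-3-yl)phenyl]-1H-indol-5-ol (target)
Conditions: H2 (1 atm), 10% Pd/C, EtOAc/MeOH, rt
Reagents that add atoms: none
Why: Catalytic hydrogenolysis of the benzyl aryl ether should free the phenol under neutral conditions that leave the indole rings and methyl ethers intact.

**Compound list**

1 | 1,2,4,5-tetramethoxybenzene | COc1cc(OC)c(OC)cc1OC | starting material
2 | 1,4-dibromo-2,3,5,6-tetramethoxybenzene | COc1c(Br)c(OC)c(OC)c(Br)c1OC | intermediate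
3 | 5-(benzyloxy)indole | c1ccc(COc2ccc3[nH]ccc3c2)cc1 | starting material
4 | 5-(benzyloxy)-1-(triisopropylsilyl)indole | CC(C)[Si](C(C)C)(C(C)C)n1ccc2cc(OCc3ccccc3)ccc21 | intermediate
5 | 5-(benzyloxy)-3-bromo-1-(triisopropylsilyl)indole | CC(C)[Si](C(C)C)(C(C)C)n1cc(Br)c2cc(OCc3ccccc3)ccc21 | intermediate
6 | [5-(benzyloxy)-1-(triisopropylsilyl)indol-3-yl]lithium | CC(C)[Si](C(C)C)(C(C)C)n1cc([Li])c2cc(OCc3ccccc3)ccc21 | intermediate
7 | [5-(benzyloxy)-1-(triisopropylsilyl)indol-3-yl]zinc chloride | CC(C)[Si](C(C)C)(C(C)C)n1cc([Zn]Cl)c2cc(OCc3ccccc3)ccc21 | intermediate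
8 | 5-(benzyloxy)-3-(4-bromo-2,3,5,6-tetramethoxyphenyl)-1-(triisopropylsilyl)indole | COc1c(Br)c(OC)c(OC)c(-c2cn([Si](C(C)C)(C(C)C)C(C)C)c3ccc(OCc4ccccc4)cc23)c1OC | intermediate
9 | 4-methoxy-2-nitrotoluene | Cc1ccc(OC)cc1[N+](=O)[O-] | starting material
10 | 4-methoxy-2-nitrobenzyl bromide | BrCc1ccc(OC)cc1[N+](=O)[O-] | intermediate
11 | {4-[5-(benzyloxy)-1-(triisopropylsilyl)indol-3-yl]-2,3,5,6-tetramethoxyphenyl}lithium | COc1c([Li])c(OC)c(OC)c(-c2cn([Si](C(C)C)(C(C)C)C(C)C)c3ccc(OCc4ccccc4)cc23)c1OC | intermediate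
12 | {4-[5-(benzyloxy)-1-(triisopropylsilyl)indol-3-yl]-2,3,5,6-tetramethoxyphenyl}zinc chloride | COc1c([Zn]Cl)c(OC)c(OC)c(-c2cn([Si](C(C)C)(C(C)C)C(C)C)c3ccc(OCc4ccccc4)cc23)c1OC | intermediate
13 | 5-(benzyloxy)-3-[2,3,5,6-tetramethoxy-4-(4-methoxy-2-nitrobenzyl)phenyl]-1-(triisopropylsilyl)indole | COc1ccc(Cc2c(OC)c(OC)c(-c3cn([Si](C(C)C)(C(C)C)C(C)C)c4ccc(OCc5ccccc5)cc34)c(OC)c2OC)c([N+](=O)[O-])c1 | intermediate
14 | 2-({4-[5-(benzyloxy)-1-(triisopropylsilyl)indol-3-yl]-2,3,5,6-tetramethoxyphenyl}methyl)-5-methoxyaniline | COc1ccc(Cc2c(OC)c(OC)c(-c3cn([Si](C(C)C)(C(C)C)C(C)C)c4ccc(OCc5ccccc5)cc34)c(OC)c2OC)c(N)c1 | intermediate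
15 | N-[2-({4-[5-(benzyloxy)-1-(triisopropylsilyl)indol-3-yl]-2,3,5,6-tetramethoxyphenyl}methyl)-5-methoxyphenyl]formamide | COc1ccc(Cc2c(OC)c(OC)c(-c3cn([Si](C(C)C)(C(C)C)C(C)C)c4ccc(OCc5ccccc5)cc34)c(OC)c2OC)c(NC=O)c1 | intermediate
16 | 5-(benzyloxy)-3-[4-(2-isocyano-4-methoxybenzyl)-2,3,5,6-tetramethoxyphenyl]-1-(triisopropylsilyl)indole | COc1ccc(Cc2c(OC)c(OC)c(-c3cn([Si](C(C)C)(C(C)C)C(C)C)c4ccc(OCc5ccccc5)cc34)c(OC)c2OC)c([N+]#[C-])c1 | intermediate
17 | lithium salt of the diarylmethane carbanion of 16 | [Li+].COc1ccc([CH-]c2c(OC)c(OC)c(-c3cn([Si](C(C)C)(C(C)C)C(C)C)c4ccc(OCc5ccccc5)cc34)c(OC)c2OC)c([N+]#[C-])c1 | intermediate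
18 | N-lithio derivative of 19 (lithiated at N1 of indole A) | COc1ccc2c(-c3c(OC)c(OC)c(-c4cn([Si](C(C)C)(C(C)C)C(C)C)c5ccc(OCc6ccccc6)cc45)c(OC)c3OC)cn([Li])c2c1 | intermediate
19 | 5-(benzyloxy)-3-[2,3,5,6-tetramethoxy-4-(6-methoxy-1H-indol-3-yl)phenyl]-1-(triisopropylsilyl)indole | COc1ccc2c(-c3c(OC)c(OC)c(-c4cn([Si](C(C)C)(C(C)C)C(C)C)c5ccc(OCc6ccccc6)cc45)c(OC)c3OC)c[nH]c2c1 | intermediate
20 | 5-(benzyloxy)-3-[2,3,5,6-tetramethoxy-4-(6-methoxy-1H-indol-3-yl)phenyl]-1H-indole | COc1ccc2c(-c3c(OC)c(OC)c(-c4c[nH]c5ccc(OCc6ccccc6)cc45)c(OC)c3OC)c[nH]c2c1 | intermediate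
21 | 3-[2,3,5,6-tetramethoxy-4-(6-methoxy-1H-indol-3-yl)phenyl]-1H-indol-5-ol | COc1ccc2c(-c3c(OC)c(OC)c(-c4c[nH]c5ccc(O)cc45)c(OC)c3OC)c[nH]c2c1 | target

**Step count**

Total steps: 11. Longest linear sequence: 9 steps (steps 2, 3, 5, 6, 7, 8, 9, 10, 11 from 5-(benzyloxy)indole; the same length from 1 through steps 1, 3, 5–11).

**Steps most likely to fail**

Step 9. The amide base may add to the isocyanide carbon, or the hindered carbanion may close slowly so that the isocyanide oligomerizes before the C2–C3 bond forms. The fallback brings indole A in preformed and sets out from 8.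
- Commercial 6-methoxyindole would be N-silylated (n-BuLi, TIPSCl, THF) to 6-methoxy-1-(triisopropylsilyl)indole F1.
- Bromination in the same flask (NBS, −78 °C) would give 3-bromo-6-methoxy-1-(triisopropylsilyl)indole F2.
- Exchange with t-BuLi at −78 °C would give [6-methoxy-1-(triisopropylsilyl)indol-3-yl]lithium F3, and ZnCl2 would convert it into [6-methoxy-1-(triisopropylsilyl)indol-3-yl]zinc chloride F4.
- Negishi coupling of F4 with 8 (Pd2(dba)3, SPhos, THF, 60 °C) should give 5-(benzyloxy)-3-{2,3,5,6-tetramethoxy-4-[6-methoxy-1-(triisopropylsilyl)indol-3-yl]phenyl}-1-(triisopropylsilyl)indole F5.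
- Removal of both silyl groups with TBAF in THF brings the route back at 20.

Step 5. Electron transfer from the organozinc to the nitrobenzyl bromide may lead to homocoupling of the benzyl unit, and transmetalation of the doubly ortho-substituted arylzinc may be slow. The fallback avoids the nitro group, sets out from 8 and comes back at 14.
- Aryllithium 11 (from 8, t-BuLi, −78 °C) would be added to commercial 2-bromo-4-methoxybenzaldehyde to give racemic (2-bromo-4-methoxyphenyl){4-[5-(benzyloxy)-1-(triisopropylsilyl)indol-3-yl]-2,3,5,6-tetramethoxyphenyl}methanol F6.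
- Ionic reduction of this strongly cation-stabilized carbinol (Et3SiH, BF3·OEt2 cat., CH2Cl2, −78 °C) should give 5-(benzyloxy)-3-[4-(2-bromo-4-methoxybenzyl)-2,3,5,6-tetramethoxyphenyl]-1-(triisopropylsilyl)indole F7.
- Buchwald–Hartwig amination with benzophenone imine (Pd2(dba)3, BINAP, NaOtBu, toluene, 80 °C) should give N-(diphenylmethylene)-2-({4-[5-(benzyloxy)-1-(triisopropylsilyl)indol-3-yl]-2,3,5,6-tetramethoxyphenyl}methyl)-5-methoxyaniline F8.
- Transimination with NH2OH·HCl and NaOAc in MeOH/THF releases aniline 14.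

Step 3. Oxidative addition into the electron-rich, doubly ortho-substituted C–Br bond may be slow, with protonation of the indolylzinc and over-coupling at the second bromide. The fallback reverses the polarity, sets out from 3 and 2 and comes back at 8.
- 3 would be silylated as in step 2 to 4 and iodinated in the same flask (NIS, THF, −78 °C) to 5-(benzyloxy)-3-iodo-1-(triisopropylsilyl)indole F9.
- Dibromide 2 would undergo single bromine–lithium exchange (n-BuLi, 1.0 equiv, THF, −78 °C) to (4-bromo-2,3,5,6-tetramethoxyphenyl)lithium F10, and ZnCl2 would give (4-bromo-2,3,5,6-tetramethoxyphenyl)zinc chloride F11.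
- Negishi coupling of F11 with F9 (Pd(PPh3)4, THF, rt → 40 °C) should give 8, the catalyst inserting into the C–I bond in preference to the hindered C–Br bond.

**Further compounds**

F1 | step 9 | 6-methoxy-1-(triisopropylsilyl)indole | COc1ccc2ccn([Si](C(C)C)(C(C)C)C(C)C)c2c1
F2 | step 9 | 3-bromo-6-methoxy-1-(triisopropylsilyl)indole | COc1ccc2c(Br)cn([Si](C(C)C)(C(C)C)C(C)C)c2c1
F3 | step 9 | [6-methoxy-1-(triisopropylsilyl)indol-3-yl]lithium | COc1ccc2c([Li])cn([Si](C(C)C)(C(C)C)C(C)C)c2c1
F4 | step 9 | [6-methoxy-1-(triisopropylsilyl)indol-3-yl]zinc chloride | COc1ccc2c([Zn]Cl)cn([Si](C(C)C)(C(C)C)C(C)C)c2c1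
F5 | step 9 | 5-(benzyloxy)-3-{2,3,5,6-tetramethoxy-4-[6-methoxy-1-(triisopropylsilyl)indol-3-yl]phenyl}-1-(triisopropylsilyl)indole | COc1ccc2c(-c3c(OC)c(OC)c(-c4cn([Si](C(C)C)(C(C)C)C(C)C)c5ccc(OCc6ccccc6)cc45)c(OC)c3OC)cn([Si](C(C)C)(C(C)C)C(C)C)c2c1
F6 | step 5 | racemic (2-bromo-4-methoxyphenyl){4-[5-(benzyloxy)-1-(triisopropylsilyl)indol-3-yl]-2,3,5,6-tetramethoxyphenyl}methanol | COc1ccc(C(O)c2c(OC)c(OC)c(-c3cn([Si](C(C)C)(C(C)C)C(C)C)c4ccc(OCc5ccccc5)cc34)c(OC)c2OC)c(Br)c1
F7 | step 5 | 5-(benzyloxy)-3-[4-(2-bromo-4-methoxybenzyl)-2,3,5,6-tetramethoxyphenyl]-1-(triisopropylsilyl)indole | COc1ccc(Cc2c(OC)c(OC)c(-c3cn([Si](C(C)C)(C(C)C)C(C)C)c4ccc(OCc5ccccc5)cc34)c(OC)c2OC)c(Br)c1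
F8 | step 5 | N-(diphenylmethylene)-2-({4-[5-(benzyloxy)-1-(triisopropylsilyl)indol-3-yl]-2,3,5,6-tetramethoxyphenyl}methyl)-5-methoxyaniline | COc1ccc(Cc2c(OC)c(OC)c(-c3cn([Si](C(C)C)(C(C)C)C(C)C)c4ccc(OCc5ccccc5)cc34)c(OC)c2OC)c(N=C(c6ccccc6)c7ccccc7)c1
F9 | step 3 | 5-(benzyloxy)-3-iodo-1-(triisopropylsilyl)indole | CC(C)[Si](C(C)C)(C(C)C)n1cc(I)c2cc(OCc3ccccc3)ccc21
F10 | step 3 | (4-bromo-2,3,5,6-tetramethoxyphenyl)lithium | COc1c(Br)c(OC)c(OC)c([Li])c1OC
F11 | step 3 | (4-bromo-2,3,5,6-tetramethoxyphenyl)zinc chloride | COc1c(Br)c(OC)c(OC)c([Zn]Cl)c1OC
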